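Ring A is disconnected at C3–C4: the vicinal oxygens on C3 and C4, with C4 also bearing a methyl group, are read as a tertiary α-ketol. In one operation a chiral carbene converts a C3 aldehyde into an acyl-anion equivalent that adds to a C4 methyl ketone, forming the C3–C4 bond, ring A and the C4 stereocentre. The precursor is a ring B cyclohexane carrying a C8 dioxolane, a propanal arm on quaternary C10 and a trans C5 acetyl group. It is made in five steps from (+)-verbenone, whose bicyclic frame sets C10 and C5; a single ozonolysis unmasks both carbonyls. Reduction, two acylations, ketal removal and C7 isopropylidenation complete the target.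

Key step: step 6

Remark: eudesmane atom numbers are used for ring B and decalin compounds; commercial (1R,5R)-(+)-verbenone is assumed to be of high enantiomeric purity, and C7 of 20–22 (either epimer, erased in step 12) is left unassigned.

Step 1
Reactants: 1 (1R,5R)-(+)-verbenone; 2 but-3-en-1-ylmagnesium bromide
Product: 4 (1R,4R,5R)-4-(but-3-en-1-yl)-4,6,6-trimethylbicyclo[3.1.1]heptan-2-one, via bromomagnesium enolate 3 (not isolated)
Conditions: CuBr·SMe2 (10 mol %), THF, −40 → 0 °C; then 1 M HCl, 0 °C
Reagents that add atoms: but-3-en-1-ylmagnesium bromide, C=CCC[Mg]Br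
Why: Copper-catalysed conjugate addition of a Grignard reagent to a β,β-disubstituted enone should deliver the butenyl group to C4 of the bicycle from the face opposite the gem-dimethyl bridge, which sets the quaternary carbon (later C10) with butenyl trans to the cyclobutane carbon that becomes the C5 substituent.

Step 2
Reactants: 4 (1R,4R,5R)-4-(but-3-en-1-yl)-4,6,6-trimethylbicyclo[3.1.1]heptan-2-one; 5 acetic anhydride
Product: 6 (4S,5R)-5-(but-3-en-1-yl)-5-methyl-4-(prop-1-en-2-yl)cyclohex-1-en-1-yl acetate
Conditions: BF3·OEt2, Zn(OAc)2, Ac2O, 0 °C → rt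
Reagents that add atoms: acetic anhydride, CC(=O)OC(C)=O
Why: Lewis-acid-promoted cyclobutane fragmentation of a nopinone-type ketone, in which the strained C1–C6 bond α to the activated carbonyl ionises, the tertiary cation loses a proton to give the isopropenyl group and the enolate is captured as its acetate, so the bridgehead carbon (later C5) keeps its configuration and ends with isopropenyl cis to methyl and trans to butenyl.

Step 3
Reactants: 6 (4S,5R)-5-(but-3-en-1-yl)-5-methyl-4-(prop-1-en-2-yl)cyclohex-1-en-1-yl acetate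
Product: 7 (3R,4S)-3-(but-3-en-1-yl)-3-methyl-4-(prop-1-en-2-yl)cyclohexan-1-one
Conditions: K2CO3 (cat.), MeOH, 0 °C → rt
Reagents that add atoms: none
Why: Carbonate-catalysed methanolysis (transesterification) of the enol acetate frees the ketone, and no stereocentre lies α to the carbonyl.

Step 4
Reactants: 7 (3R,4S)-3-(but-3-en-1-yl)-3-methyl-4-(prop-1-en-2-yl)cyclohexan-1-one; 8 ethylene glycol
Product: 9 (7R,8S)-7-(but-3-en-1-yl)-7-methyl-8-(prop-1-en-2-yl)-1,4-dioxaspiro[4.5]decane
Conditions: HOCH2CH2OH, PPTS (cat.), benzene, reflux, Dean–Stark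
Reagents that add atoms: ethylene glycol, OCCO
Why: Acid-catalysed ketalisation with azeotropic removal of water masks C8, the mild pyridinium acid leaving the isopropenyl and vinyl groups where they are.

Step 5
Reactants: 9 (7R,8S)-7-(but-3-en-1-yl)-7-methyl-8-(prop-1-en-2-yl)-1,4-dioxaspiro[4.5]decane
Product: 11 3-[(7R,8R)-8-acetyl-7-methyl-1,4-dioxaspiro[4.5]decan-7-yl]propanal, via bis-ozonide 10 (not isolated)
Conditions: O3, CH2Cl2, −78 °C; then PPh3, −78 °C → rt; used without storage
Reagents that add atoms: ozone, [O-][O+]=O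
Why: Ozonolysis with reductive work-up cleaves both terminal alkenes in one operation, the isopropenyl group giving the C4 methyl ketone and the butenyl group the C3 aldehyde, while the neutral conditions spare the ketal and the C5 centre α to the new ketone.

Step 6
Reactants: 11 3-[(7R,8R)-8-acetyl-7-methyl-1,4-dioxaspiro[4.5]decan-7-yl]propanal
Product: 12 (4S,5R,10R)-4α-hydroxy-8,8-ethylenedioxy-5αH-eudesman-3-one (4β-methyl, 10β-methyl, trans ring fusion)
Conditions: the matched enantiomer of cis-2-(pentafluorophenyl)-5a,10b-dihydro-4H,6H-indeno[2,1-b][1,2,4]triazolo[4,3-d][1,4]oxazin-2-ium tetrafluoroborate (15 mol %), Et3N (15 mol %), toluene, 23 °C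
Reagents that add atoms: none
Why: The free carbene (from the triazolium salt and Et3N) adds to the C3 aldehyde and proton transfer gives the enaminol, an acyl-anion equivalent whose carbon attacks the C4 ketone; proton transfer to the new alkoxide and loss of the carbene release the α-ketol. The closest known reaction type is the carbene-catalysed intramolecular crossed aldehyde–ketone benzoin cyclisation, established for aliphatic aldehydes and six-membered tertiary α-ketols, also with chiral triazolium salts. Ring A closes by a 6-exo-trig attack. C4 is set in a chair-like transition state in which both arms are equatorial on ring B, the bulky azolium sits equatorial at C3 and the enaminol O–H, axial on the α face, hydrogen-bonds to the ketone oxygen, which therefore lies equatorial (α) with the methyl group axial (β), i.e. bonding on the Re face of the ketone; the catalyst antipode that leaves the Re face of the acyl-anion carbon open reinforces this. The step needs crossed chemoselectivity, which is built in because only the aldehyde can become the nucleophile and the C4 ketone is the only carbonyl in reach (C8 is masked), and it needs freedom from aldol closure and from epimerisation at C5, both secured by the weak amine base and the absence of alkoxide.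

Step 7
Reactants: 12 (4S,5R,10R)-4α-hydroxy-8,8-ethylenedioxy-5αH-eudesman-3-one
Product: 13 (3S,4S,5R,10R)-8,8-ethylenedioxy-5αH-eudesmane-3β,4α-diol
Conditions: NaBH4, MeOH, 0 °C
Reagents that add atoms: none
Why: Borohydride reduction of the cyclohexanone by axial hydride attack from the α face, away from the axial 4β-methyl group next door, should give the equatorial 3β-alcohol trans to the 4α-hydroxyl.

Step 8
Reactants: 13 (3S,4S,5R,10R)-8,8-ethylenedioxy-5αH-eudesmane-3β,4α-diol; 14 (R)-2-methylbutanoic acid
Product: 15 3β-[(R)-2-methylbutanoyloxy]-8,8-ethylenedioxy-5αH-eudesman-4α-ol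
Conditions: DCC, DMAP (cat.), CH2Cl2, 0 °C → rt
Reagents that add atoms: (R)-2-methylbutanoic acid, CC[C@@H](C)C(=O)O
Why: Steglich esterification acylates only the secondary C3 hydroxyl, the tertiary C4 hydroxyl being inert to the carbodiimide-activated acid at room temperature, and the mild conditions keep the α-centre of the acid intact.

Step 9
Reactants: 15 3β-[(R)-2-methylbutanoyloxy]-8,8-ethylenedioxy-5αH-eudesman-4α-ol; 5 acetic anhydride
Product: 16 4α-acetoxy-3β-[(R)-2-methylbutanoyloxy]-8,8-ethylenedioxy-5αH-eudesmane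
Conditions: Ac2O (excess), DMAP (1 equiv), Et3N, CH2Cl2, 40 °C
Reagents that add atoms: acetic anhydride, CC(=O)OC(C)=O
Why: DMAP-catalysed acetylation of a tertiary alcohol with excess anhydride and gentle heating, the secondary ester already in place having no drive to migrate to the more hindered tertiary oxygen.

Step 10
Reactants: 16 4α-acetoxy-3β-[(R)-2-methylbutanoyloxy]-8,8-ethylenedioxy-5αH-eudesmane
Product: 17 4α-acetoxy-3β-[(R)-2-methylbutanoyloxy]-5αH-eudesman-8-one
Conditions: 2 M HCl, THF, rt
Reagents that add atoms: water, O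
Why: Acid-catalysed hydrolysis of the dioxolane in dilute aqueous acid at room temperature, which the secondary ester and the tertiary acetate tolerate.

Step 11
Reactants: 17 4α-acetoxy-3β-[(R)-2-methylbutanoyloxy]-5αH-eudesman-8-one; 18 acetone
Product: 21 4α-acetoxy-11-hydroxy-3β-[(R)-2-methylbutanoyloxy]-5αH-eudesman-8-one, via lithium enolate 19 (not isolated), via lithium aldolate 20 (not isolated)
Conditions: LiN(SiMe3)2 (1.05 equiv), THF, −78 °C; acetone (excess), −78 °C; AcOH, −78 °C
Reagents that add atoms: acetone, CC(C)=O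
Why: Kinetic enolisation followed by aldol addition, in which the amide base removes a ketone α-proton much faster than an ester α-proton and takes it from C7 and not from the neopentyl C9, and the enolate adds to acetone before proton exchange if kept at −78 °C and quenched cold.

Step 12
Reactants: 21 4α-acetoxy-11-hydroxy-3β-[(R)-2-methylbutanoyloxy]-5αH-eudesman-8-one
Product: 23 (3S,4S,5R,10R)-4α-acetoxy-3β-[(R)-2-methylbutanoyloxy]eudesm-7(11)-en-8-one (CNP0111007.1), via tertiary mesylate 22 (not isolated)
Conditions: MsCl, Et3N, DMAP (cat.), CH2Cl2, 0 °C → rt; then DBU, rt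
Reagents that add atoms: none
Why: Mesylation of the tertiary aldol hydroxyl and base-mediated E1cB elimination through the C7 enolate should give the conjugated, tetrasubstituted C7=C11 alkene and erase the C7 centre.

Compound list
1 | (1R,5R)-(+)-verbenone, (1R,5R)-4,6,6-trimethylbicyclo[3.1.1]hept-3-en-2-one | CC1=CC(=O)[C@@H]2C[C@H]1C2(C)C | starting material
2 | but-3-en-1-ylmagnesium bromide | C=CCC[Mg]Br | starting material
3 | bromomagnesium C2–C3 enolate of 4 | Br[Mg]OC1=C[C@@](C)(CCC=C)[C@H]2C[C@@H]1C2(C)C | intermediate (not isolated)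
4 | (1R,4R,5R)-4-(but-3-en-1-yl)-4,6,6-trimethylbicyclo[3.1.1]heptan-2-one (butenyl anti to the gem-dimethyl bridge) | O=C1C[C@@](C)(CCC=C)[C@H]2C[C@@H]1C2(C)C | intermediate
5 | acetic anhydride | CC(=O)OC(C)=O | starting material
6 | (4S,5R)-5-(but-3-en-1-yl)-5-methyl-4-(prop-1-en-2-yl)cyclohex-1-en-1-yl acetate | C=CCC[C@]1(C)CC(OC(C)=O)=CC[C@H]1C(C)=C | intermediate
7 | (3R,4S)-3-(but-3-en-1-yl)-3-methyl-4-(prop-1-en-2-yl)cyclohexan-1-one | C=CCC[C@]1(C)CC(=O)CC[C@H]1C(C)=C | intermediate
8 | ethylene glycol | OCCO | starting material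
9 | (7R,8S)-7-(but-3-en-1-yl)-7-methyl-8-(prop-1-en-2-yl)-1,4-dioxaspiro[4.5]decane | C=CCC[C@]1(C)CC2(OCCO2)CC[C@H]1C(C)=C | intermediate
10 | bis-ozonide of 9 (a 1,2,4-trioxolane at each former alkene, trioxolane carbons unassigned) | C1(CC[C@]2(C)CC3(OCCO3)CC[C@H]2C4(C)OOCO4)OOCO1 | intermediate (not isolated)
11 | 3-[(7R,8R)-8-acetyl-7-methyl-1,4-dioxaspiro[4.5]decan-7-yl]propanal (3,4-seco keto-aldehyde; acetyl trans to the propanal arm) | O=CCC[C@]1(C)CC2(OCCO2)CC[C@H]1C(C)=O | intermediate
12 | (4S,5R,10R)-4α-hydroxy-8,8-ethylenedioxy-5αH-eudesman-3-one | O=C1CC[C@]2(C)CC3(OCCO3)CC[C@H]2[C@]1(C)O | intermediate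
13 | (3S,4S,5R,10R)-8,8-ethylenedioxy-5αH-eudesmane-3β,4α-diol | O[C@H]1CC[C@]2(C)CC3(OCCO3)CC[C@H]2[C@]1(C)O | intermediate
14 | (R)-2-methylbutanoic acid | CC[C@@H](C)C(=O)O | starting material
15 | 3β-[(R)-2-methylbutanoyloxy]-8,8-ethylenedioxy-5αH-eudesman-4α-ol | CC[C@@H](C)C(=O)O[C@H]1CC[C@]2(C)CC3(OCCO3)CC[C@H]2[C@]1(C)O | intermediate
16 | 4α-acetoxy-3β-[(R)-2-methylbutanoyloxy]-8,8-ethylenedioxy-5αH-eudesmane | CC[C@@H](C)C(=O)O[C@H]1CC[C@]2(C)CC3(OCCO3)CC[C@H]2[C@]1(C)OC(C)=O | intermediate
17 | 4α-acetoxy-3β-[(R)-2-methylbutanoyloxy]-5αH-eudesman-8-one | CC[C@@H](C)C(=O)O[C@H]1CC[C@]2(C)CC(=O)CC[C@H]2[C@]1(C)OC(C)=O | intermediate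
18 | acetone | CC(C)=O | starting material
19 | lithium C7–C8 enolate of 17 | CC[C@@H](C)C(=O)O[C@H]1CC[C@]2(C)CC(O[Li])=CC[C@H]2[C@]1(C)OC(C)=O | intermediate (not isolated)
20 | lithium aldolate (C11 alkoxide) of 21 | CC[C@@H](C)C(=O)O[C@H]1CC[C@]2(C)CC(=O)C(C(C)(C)O[Li])C[C@H]2[C@]1(C)OC(C)=O | intermediate (not isolated)
21 | 4α-acetoxy-11-hydroxy-3β-[(R)-2-methylbutanoyloxy]-5αH-eudesman-8-one | CC[C@@H](C)C(=O)O[C@H]1CC[C@]2(C)CC(=O)C(C(C)(C)O)C[C@H]2[C@]1(C)OC(C)=O | intermediate
22 | C11 methanesulfonate of 21 | CC[C@@H](C)C(=O)O[C@H]1CC[C@]2(C)CC(=O)C(C(C)(C)OS(C)(=O)=O)C[C@H]2[C@]1(C)OC(C)=O | intermediate (not isolated)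
23 | (3S,4S,5R,10R)-4α-acetoxy-3β-[(R)-2-methylbutanoyloxy]eudesm-7(11)-en-8-one, CNP0111007.1 | CC[C@@H](C)C(=O)O[C@H]1CC[C@]2(C)CC(=O)C(=C(C)C)C[C@H]2[C@]1(C)OC(C)=O | target

Total step count: 12. Longest linear sequence: 12 steps, from 1 to 23.

Steps most likely to fail

Step 6. The closure may show poor facial selectivity at the C4 carbonyl, because the developing 1,3-diaxial contact between the C4 and C10 methyl groups could steer bonding toward the 4-epimer, or aldol closure may overtake carbene addition. The fallback sets out from 11 and comes back at 12. Reductive carbonyl coupling of the aldehyde and the ketone (McMurry coupling; TiCl3(DME)1.5, Zn–Cu couple, DME, reflux, slow addition) would join C3 and C4 as the ring A alkene 8,8-ethylenedioxy-5αH-eudesm-3-ene F1. Dihydroxylation (OsO4 cat., NMO, acetone–water) should occur on the α face, opposite the axial C10 methyl group, to give 8,8-ethylenedioxy-5αH-eudesmane-3α,4α-diol F2. Oxidation of the secondary hydroxyl alone (SO3·pyridine, DMSO, Et3N) would then give 12.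

Step 11. The base may also deprotonate the acetate or the α-carbon of the methylbutanoate, and the aldol addition may be reversed by proton transfer to acetone. The fallback sets out from 17 and comes back at 21. Soft enolisation (Me3SiOTf, Et3N, CH2Cl2, 0 °C), which leaves esters alone, would give the C7–C8 trimethylsilyl enol ether of 17 F5. A Mukaiyama aldol addition to acetone (TiCl4, CH2Cl2, −78 °C) would then give 21 without any strong base.

Step 2. The tertiary cation may be captured by acetate or by the terminal alkene instead of losing a proton cleanly, or the alkene may be acylated. The fallback sets out from 4 and comes back at 7, so that step 3 is not needed. Iodide-assisted opening of the cyclobutane (Me3SiI, CH2Cl2, 0 °C) would give [(4R,5R)-5-(but-3-en-1-yl)-4-(2-iodopropan-2-yl)-5-methylcyclohex-1-en-1-yl]oxytrimethylsilane F3. Aqueous work-up would hydrolyse it to (3R,4R)-3-(but-3-en-1-yl)-4-(2-iodopropan-2-yl)-3-methylcyclohexan-1-one F4. Elimination toward a methyl group with DBU in toluene would then give 7.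

Further compounds
F1 | step 6 | 8,8-ethylenedioxy-5αH-eudesm-3-ene | CC1=CCC[C@]2(C)CC3(OCCO3)CC[C@@H]12
F2 | step 6 | 8,8-ethylenedioxy-5αH-eudesmane-3α,4α-diol | O[C@@H]1CC[C@]2(C)CC3(OCCO3)CC[C@H]2[C@]1(C)O
F3 | step 2 | [(4R,5R)-5-(but-3-en-1-yl)-4-(2-iodopropan-2-yl)-5-methylcyclohex-1-en-1-yl]oxytrimethylsilane | C=CCC[C@]1(C)CC(O[Si](C)(C)C)=CC[C@H]1C(C)(C)I
F4 | step 2 | (3R,4R)-3-(but-3-en-1-yl)-4-(2-iodopropan-2-yl)-3-methylcyclohexan-1-one | C=CCC[C@]1(C)CC(=O)CC[C@H]1C(C)(C)I
F5 | step 11 | C7–C8 trimethylsilyl enol ether of 17 | CC[C@@H](C)C(=O)O[C@H]1CC[C@]2(C)CC(O[Si](C)(C)C)=CC[C@H]2[C@]1(C)OC(C)=O
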